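Ring A is made from open-chain pieces, because its four adjacent substituents (the C4 carbon on C4a, O1 on C8a, prenyl on C8, hydroxyl on C7) put the prenyl group between two oxygens, which substitution of a resorcinol does not deliver cleanly. A vinylketene, released by light from the diazo enone N2CH–CO–CH=CH–CH2OTBS, joins the siloxyalkyne prenyl–C≡C–OTIPS and in one operation forms C8–C8a, C6–C7 and C4a–C8a (C7–C8 is the alkyne bond itself). The phenol obtained has both oxygens differentiated and a benzylic carbon that becomes C4. Ring C is then closed with ring B in place, and C3 is set as R by dynamic kinetic transfer hydrogenation and reoxidation.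

Key step: step 4

Remark on the structure: isoflavanone numbering is used (O1, C2, C3, C4, C4a, C5 to C8, C8a; ring A is the benzo ring, ring C the pyranone, ring B the 2,2-dimethylchroman-6-yl group on C3); the target SMILES corresponds to the 3R configuration.
Remark on supply: ethyl 4-methylpent-3-enoate, (tert-butyldimethylsilyloxy)acetaldehyde, 1-(triphenylphosphoranylidene)propan-2-one and 2,2-dimethylchroman-6-carbaldehyde are taken as purchasable.

Step 1
Reactants: 1 ethyl 4-methylpent-3-enoate
Product: 4 triisopropyl[(5-methylhex-4-en-1-yn-1-yl)oxy]silane, via lithium dibromo enolate 2 (not isolated), via lithium ynolate 3 (not isolated)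
Conditions: CH2Br2, lithium 2,2,6,6-tetramethylpiperidide, THF, −78 °C; n-BuLi, −78 °C → rt; i-Pr3SiOTf, −78 → 0 °C
Reagents that add atoms: dibromomethane, BrCBr (supplies the alkyne carbon that carries the prenyl group); triisopropylsilyl triflate, CC(C)[Si](OS(=O)(=O)C(F)(F)F)(C(C)C)C(C)C
Why: Kowalski ester homologation, in which dibromomethyllithium adds to the ester, enolate 2 undergoes bromine–lithium exchange and 1,2-shift to ynolate 3, and the bulky silyl triflate traps the ynolate on oxygen, while the low temperature should keep the β,γ-alkene out of conjugation.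

Step 2
Reactants: 5 (tert-butyldimethylsilyloxy)acetaldehyde, 6 1-(triphenylphosphoranylidene)propan-2-one
Product: 7 (E)-5-(tert-butyldimethylsilyloxy)pent-3-en-2-one
Conditions: CH2Cl2, rt → 40 °C
Reagents that add atoms: none
Why: Wittig olefination with a ketone-stabilised ylide, which should give the E enone selectively.

Step 3
Reactants: 7 (E)-5-(tert-butyldimethylsilyloxy)pent-3-en-2-one
Product: 9 (E)-5-(tert-butyldimethylsilyloxy)-1-diazopent-3-en-2-one, via trifluoroacetyl diketone 8 (not isolated)
Conditions: LiN(SiMe3)2, THF, −78 °C; CF3CO2CH2CF3, −78 °C; cold dilute aq. HCl work-up; crude 8 carried on, 4-acetamidobenzenesulfonyl azide, Et3N, H2O (1 equiv), MeCN, rt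
Reagents that add atoms: 2,2,2-trifluoroethyl trifluoroacetate, O=C(OCC(F)(F)F)C(F)(F)F (its trifluoroacetyl group is held only by 8); 4-acetamidobenzenesulfonyl azide, CC(=O)Nc1ccc(cc1)S(=O)(=O)N=[N+]=[N-] (supplies the two diazo nitrogens)
Why: Detrifluoroacetylative diazo transfer (a deacylative Regitz-type transfer), in which the kinetic methyl enolate is trifluoroacetylated to the activated diketone 8, which takes up the diazo group and loses the trifluoroacetyl group as an acyl sulfonamide, so that neither diazomethane nor an acylation prone to pyrazoline formation is needed.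

Step 4
Reactants: 9 (E)-5-(tert-butyldimethylsilyloxy)-1-diazopent-3-en-2-one, 4 triisopropyl[(5-methylhex-4-en-1-yn-1-yl)oxy]silane
Product: 14 6-[(tert-butyldimethylsilyloxy)methyl]-2-(3-methylbut-2-enyl)-3-(triisopropylsilyloxy)phenol, via vinylketene 10 (not isolated), via vinylcyclobutenone 11 (not isolated), via dienylketene 12 (not isolated), via cyclohexadienone 13 (not isolated)
Conditions: 4 (1.5 equiv), hν (254 nm, low-pressure mercury lamps, quartz), degassed ClCH2CH2Cl, rt; then 80 °C
Reagents that add atoms: none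
Why: Light expels N2 from 9 and Wolff rearrangement gives vinylketene 10, whose carbonyl carbon is attacked by the nucleophilic, prenyl-bearing carbon of the siloxyalkyne in a (2+2) cycloaddition to cyclobutenone 11, which forms C8–C8a and C6–C7. Four-electron electrocyclic opening of 11 gives dienylketene 12, and ring A closes by six-electron disrotatory electrocyclisation between the ketene carbon and the diene terminus (C4a–C8a), after which dienone 13 tautomerises to the phenol. The closest known reaction type is the Danheiser benzannulation in its photochemical diazo ketone variant with siloxyalkynes. No stereocentre is created, and the only selectivity needed is the orientation of the (2+2) step, which the oxygen-polarised triple bond secures so that the prenyl group ends between the free phenol (future O1) and the silyl ether (future 7-OH). The excess of alkyne should outrun capture of the ketene by the product phenol, and the final heating should drive any remaining cyclobutenone through to the arene.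

Step 5
Reactants: 14 6-[(tert-butyldimethylsilyloxy)methyl]-2-(3-methylbut-2-enyl)-3-(triisopropylsilyloxy)phenol
Product: 15 6-(hydroxymethyl)-2-(3-methylbut-2-enyl)-3-(triisopropylsilyloxy)phenol
Conditions: HF·pyridine, pyridine, THF, 0 °C
Reagents that add atoms: none
Why: Selective desilylation, since acid-assisted fluoride cleaves the primary alkyl tert-butyldimethylsilyl ether much faster than the hindered aryl triisopropylsilyl ether, and the pyridine buffer should spare the prenyl group and the electron-rich benzylic alcohol.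

Step 6
Reactants: 15 6-(hydroxymethyl)-2-(3-methylbut-2-enyl)-3-(triisopropylsilyloxy)phenol
Product: 16 2-hydroxy-3-(3-methylbut-2-enyl)-4-(triisopropylsilyloxy)benzaldehyde
Conditions: MnO2 (excess), CH2Cl2, rt
Reagents that add atoms: none
Why: Benzylic oxidation with MnO2 stops at the aldehyde, which is held by a hydrogen bond to the ortho hydroxyl, and should leave phenol, alkene and silyl ether untouched.

Step 7
Reactants: 17 2,2-dimethylchroman-6-carbaldehyde
Product: 18 (2,2-dimethylchroman-6-yl)methanol
Conditions: NaBH4, MeOH, 0 °C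
Reagents that add atoms: none
Why: Borohydride reduction of an aryl aldehyde to the benzylic alcohol.

Step 8
Reactants: 18 (2,2-dimethylchroman-6-yl)methanol
Product: 19 6-(chloromethyl)-2,2-dimethylchroman
Conditions: SOCl2, CH2Cl2, 0 °C
Reagents that add atoms: thionyl chloride, O=S(Cl)Cl
Why: Nucleophilic substitution through the chlorosulfite converts the electron-rich benzylic alcohol into the chloride, which is used at once.

Step 9
Reactants: 19 6-(chloromethyl)-2,2-dimethylchroman, 16 2-hydroxy-3-(3-methylbut-2-enyl)-4-(triisopropylsilyloxy)benzaldehyde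
Product: 21 6-[2-(2,2-dimethylchroman-6-yl)-1-hydroxyethyl]-2-(3-methylbut-2-enyl)-3-(triisopropylsilyloxy)phenol (racemic), via benzylic Grignard reagent 20 (not isolated)
Conditions: Mg turnings, THF, 0 °C (slow addition of 19); then 16 (0.4 equiv), −20 °C → rt; aq. NH4Cl
Reagents that add atoms: magnesium, [Mg] (held only by 20)
Why: Grignard addition, in which the first equivalent of 20 deprotonates the phenol and the second adds to the aldehyde; the new carbinol centre forms as a racemate and is erased in step 10.

Step 10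
Reactants: 21 6-[2-(2,2-dimethylchroman-6-yl)-1-hydroxyethyl]-2-(3-methylbut-2-enyl)-3-(triisopropylsilyloxy)phenol
Product: 22 2-(2,2-dimethylchroman-6-yl)-1-[2-hydroxy-3-(3-methylbut-2-enyl)-4-(triisopropylsilyloxy)phenyl]ethan-1-one
Conditions: MnO2 (excess), CH2Cl2, rt
Reagents that add atoms: none
Why: Benzylic oxidation with MnO2 converts the secondary alcohol into the ortho-hydroxyaryl ketone under neutral conditions that tolerate the free phenol.

Step 11
Reactants: 22 2-(2,2-dimethylchroman-6-yl)-1-[2-hydroxy-3-(3-methylbut-2-enyl)-4-(triisopropylsilyloxy)phenyl]ethan-1-one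
Product: 25 3-(2,2-dimethylchroman-6-yl)-8-(3-methylbut-2-enyl)-7-(triisopropylsilyloxy)chroman-4-one (racemic), via Mannich base 23 (not isolated), via aryl vinyl ketone 24 (not isolated)
Conditions: (CH2O)n, Et2NH, EtOH, 60 °C
Reagents that add atoms: paraformaldehyde (as formaldehyde), C=O (becomes C2); diethylamine, CCNCC (held only by 23)
Why: Formaldehyde annulation of a 2-hydroxydeoxybenzoin, in which a Mannich reaction at the doubly activated methylene gives 23, loss of diethylamine gives enone 24, and the ortho phenol closes ring C by 6-endo oxa-Michael addition; C3 forms as a racemate.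

Step 12
Reactants: 25 3-(2,2-dimethylchroman-6-yl)-8-(3-methylbut-2-enyl)-7-(triisopropylsilyloxy)chroman-4-one (racemic)
Product: 26 (3R,4R)-3-(2,2-dimethylchroman-6-yl)-8-(3-methylbut-2-enyl)-7-(triisopropylsilyloxy)chroman-4-ol (cis)
Conditions: RuCl[(R,R)-TsDPEN](p-cymene) (2 mol %), HCO2H, Et3N (excess), EtOAc, 40 °C
Reagents that add atoms: none
Why: Noyori-type asymmetric transfer hydrogenation with dynamic kinetic resolution, in which the (R,R)-catalyst delivers hydride to one carbonyl face to set C4 as R, reduces the 3R ketone faster to the cis alcohol and so fixes C3 as R, while triethylamine keeps the two ketone enantiomers in equilibrium through the enol.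

Step 13
Reactants: 26 (3R,4R)-3-(2,2-dimethylchroman-6-yl)-8-(3-methylbut-2-enyl)-7-(triisopropylsilyloxy)chroman-4-ol
Product: 27 (3R)-3-(2,2-dimethylchroman-6-yl)-8-(3-methylbut-2-enyl)-7-(triisopropylsilyloxy)chroman-4-one
Conditions: Dess–Martin periodinane, CH2Cl2, 0 °C
Reagents that add atoms: none
Why: Dess–Martin oxidation returns the C4 ketone under non-basic conditions, so the C3 centre set in step 12 should not epimerise.

Step 14
Reactants: 27 (3R)-3-(2,2-dimethylchroman-6-yl)-8-(3-methylbut-2-enyl)-7-(triisopropylsilyloxy)chroman-4-one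
Product: 28 (3R)-3-(2,2-dimethylchroman-6-yl)-7-hydroxy-8-(3-methylbut-2-enyl)chroman-4-one (CNP0139927.1)
Conditions: KHF2, MeOH, rt
Reagents that add atoms: none
Why: Fluoride desilylation, in which bifluoride cleaves the aryl silyl ether activated by the para carbonyl group in a weakly acidic medium where the enolisable C3 centre should keep its R configuration.

Compound list

1 | ethyl 4-methylpent-3-enoate | CCOC(=O)CC=C(C)C | starting material
2 | lithium 1,1-dibromo-5-methylhexa-1,4-dien-2-olate | [Li+].[O-]C(CC=C(C)C)=C(Br)Br | intermediate (not isolated)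
3 | lithium 5-methylhex-4-en-1-yn-1-olate | [Li+].[O-]C#CCC=C(C)C | intermediate (not isolated)
4 | triisopropyl[(5-methylhex-4-en-1-yn-1-yl)oxy]silane | CC(C)=CCC#CO[Si](C(C)C)(C(C)C)C(C)C | intermediate
5 | (tert-butyldimethylsilyloxy)acetaldehyde | CC(C)(C)[Si](C)(C)OCC=O | starting material
6 | 1-(triphenylphosphoranylidene)propan-2-one | CC(=O)C=P(c1ccccc1)(c1ccccc1)c1ccccc1 | starting material
7 | (E)-5-(tert-butyldimethylsilyloxy)pent-3-en-2-one | CC(=O)/C=C/CO[Si](C)(C)C(C)(C)C | intermediate
8 | (E)-7-(tert-butyldimethylsilyloxy)-1,1,1-trifluorohept-5-ene-2,4-dione | O=C(CC(=O)/C=C/CO[Si](C)(C)C(C)(C)C)C(F)(F)F | intermediate (not isolated)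
9 | (E)-5-(tert-butyldimethylsilyloxy)-1-diazopent-3-en-2-one | [N-]=[N+]=CC(=O)/C=C/CO[Si](C)(C)C(C)(C)C | intermediate
10 | (3E)-5-(tert-butyldimethylsilyloxy)penta-1,3-dien-1-one (vinylketene) | O=C=C/C=C/CO[Si](C)(C)C(C)(C)C | intermediate (not isolated)
11 | 4-[(E)-3-(tert-butyldimethylsilyloxy)prop-1-enyl]-2-(3-methylbut-2-enyl)-3-(triisopropylsilyloxy)cyclobut-2-en-1-one (racemic) | O=C1C(CC=C(C)C)=C(O[Si](C(C)C)(C(C)C)C(C)C)C1/C=C/CO[Si](C)(C)C(C)(C)C | intermediate (not isolated)
12 | 7-(tert-butyldimethylsilyloxy)-2-(3-methylbut-2-enyl)-3-(triisopropylsilyloxy)hepta-1,3,5-trien-1-one (dienylketene; C2 and C5 cis across C3=C4, C5=C6 E) | O=C=C(CC=C(C)C)/C(O[Si](C(C)C)(C(C)C)C(C)C)=C\C=C\CO[Si](C)(C)C(C)(C)C | intermediate (not isolated)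
13 | 6-[(tert-butyldimethylsilyloxy)methyl]-2-(3-methylbut-2-enyl)-3-(triisopropylsilyloxy)cyclohexa-2,4-dien-1-one | O=C1C(CC=C(C)C)=C(O[Si](C(C)C)(C(C)C)C(C)C)C=CC1CO[Si](C)(C)C(C)(C)C | intermediate (not isolated)
14 | 6-[(tert-butyldimethylsilyloxy)methyl]-2-(3-methylbut-2-enyl)-3-(triisopropylsilyloxy)phenol | CC(C)=CCc1c(O[Si](C(C)C)(C(C)C)C(C)C)ccc(CO[Si](C)(C)C(C)(C)C)c1O | intermediate
15 | 6-(hydroxymethyl)-2-(3-methylbut-2-enyl)-3-(triisopropylsilyloxy)phenol | CC(C)=CCc1c(O[Si](C(C)C)(C(C)C)C(C)C)ccc(CO)c1O | intermediate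
16 | 2-hydroxy-3-(3-methylbut-2-enyl)-4-(triisopropylsilyloxy)benzaldehyde | CC(C)=CCc1c(O[Si](C(C)C)(C(C)C)C(C)C)ccc(C=O)c1O | intermediate
17 | 2,2-dimethylchroman-6-carbaldehyde | CC1(C)CCc2cc(C=O)ccc2O1 | starting material
18 | (2,2-dimethylchroman-6-yl)methanol | CC1(C)CCc2cc(CO)ccc2O1 | intermediate
19 | 6-(chloromethyl)-2,2-dimethylchroman | CC1(C)CCc2cc(CCl)ccc2O1 | intermediate
20 | (2,2-dimethylchroman-6-yl)methylmagnesium chloride | CC1(C)CCc2cc(C[Mg]Cl)ccc2O1 | intermediate (not isolated)
21 | 6-[2-(2,2-dimethylchroman-6-yl)-1-hydroxyethyl]-2-(3-methylbut-2-enyl)-3-(triisopropylsilyloxy)phenol (racemic) | CC(C)=CCc1c(O[Si](C(C)C)(C(C)C)C(C)C)ccc(C(O)Cc2ccc3c(c2)CCC(C)(C)O3)c1O | intermediate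
22 | 2-(2,2-dimethylchroman-6-yl)-1-[2-hydroxy-3-(3-methylbut-2-enyl)-4-(triisopropylsilyloxy)phenyl]ethan-1-one | CC(C)=CCc1c(O[Si](C(C)C)(C(C)C)C(C)C)ccc(C(=O)Cc2ccc3c(c2)CCC(C)(C)O3)c1O | intermediate
23 | 3-(diethylamino)-2-(2,2-dimethylchroman-6-yl)-1-[2-hydroxy-3-(3-methylbut-2-enyl)-4-(triisopropylsilyloxy)phenyl]propan-1-one (racemic) | CCN(CC)CC(C(=O)c1ccc(O[Si](C(C)C)(C(C)C)C(C)C)c(CC=C(C)C)c1O)c1ccc2c(c1)CCC(C)(C)O2 | intermediate (not isolated)
24 | 2-(2,2-dimethylchroman-6-yl)-1-[2-hydroxy-3-(3-methylbut-2-enyl)-4-(triisopropylsilyloxy)phenyl]prop-2-en-1-one | C=C(C(=O)c1ccc(O[Si](C(C)C)(C(C)C)C(C)C)c(CC=C(C)C)c1O)c1ccc2c(c1)CCC(C)(C)O2 | intermediate (not isolated)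
25 | 3-(2,2-dimethylchroman-6-yl)-8-(3-methylbut-2-enyl)-7-(triisopropylsilyloxy)chroman-4-one (racemic) | CC(C)=CCc1c(O[Si](C(C)C)(C(C)C)C(C)C)ccc2c1OCC(c1ccc3c(c1)CCC(C)(C)O3)C2=O | intermediate
26 | (3R,4R)-3-(2,2-dimethylchroman-6-yl)-8-(3-methylbut-2-enyl)-7-(triisopropylsilyloxy)chroman-4-ol | CC(C)=CCc1c(O[Si](C(C)C)(C(C)C)C(C)C)ccc2c1OC[C@@H](c1ccc3c(c1)CCC(C)(C)O3)[C@H]2O | intermediate
27 | (3R)-3-(2,2-dimethylchroman-6-yl)-8-(3-methylbut-2-enyl)-7-(triisopropylsilyloxy)chroman-4-one | CC(C)=CCc1c(O[Si](C(C)C)(C(C)C)C(C)C)ccc2c1OC[C@@H](c1ccc3c(c1)CCC(C)(C)O3)C2=O | intermediate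
28 | (3R)-3-(2,2-dimethylchroman-6-yl)-7-hydroxy-8-(3-methylbut-2-enyl)chroman-4-one | CC(C)=CCc1c(O)ccc2c1OC[C@@H](c1ccc3c(c1)CCC(C)(C)O3)C2=O | target

Total step count: 14. Longest linear sequence: 11 steps (steps 2, 3, 4, 5, 6, 9, 10, 11, 12, 13, 14).

Steps most likely to fail

Step 4. The vinylketene may be captured by the phenol product or by a second ketene instead of the alkyne, the diazo enone may be lost to light-induced isomerisation or intermolecular dipolar addition, or the cascade may stall before aromatisation. The fallback gives up building ring A and takes it from a purchased arene. Because no compound before 14 contains an arene, it sets out from no numbered compound but from purchased 1,3-bis(methoxymethoxy)benzene F1, and it comes back to the route at salicylaldehyde 16, so that steps 1 to 6 fall away. Lithiation between the two acetal oxygens (n-BuLi, THF, 0 °C) and alkylation with prenyl bromide should give 1,3-bis(methoxymethoxy)-2-(3-methylbut-2-enyl)benzene F2. A second directed ortho-lithiation (n-BuLi, TMEDA) and quench with DMF should give 2,4-bis(methoxymethoxy)-3-(3-methylbut-2-enyl)benzaldehyde F3. HCl in MeOH should release 2,4-dihydroxy-3-(3-methylbut-2-enyl)benzaldehyde F4. Silylation with i-Pr3SiCl and imidazole should then take place at the 4-hydroxyl only, the 2-hydroxyl being tied up in the hydrogen bond to the aldehyde, and give 16.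

Step 1. The carbenoid base may deprotonate the doubly activated α-methylene of the β,γ-unsaturated ester in competition with addition, and the alkene may move into conjugation. The fallback sets out from ester 1 and comes back at siloxyalkyne 4 by way of ynolate 3, reaching the ynolate by oxidation of an acetylide instead of by homologation. Reduction with i-Bu2AlH at −78 °C should give 4-methylpent-3-enal F5, and dibromo-olefination (CBr4, PPh3, CH2Cl2, 0 °C) should give 1,1-dibromo-5-methylhexa-1,4-diene F6. Two equivalents of n-BuLi should convert F6 into (5-methylhex-4-en-1-yn-1-yl)lithium F7 (Corey–Fuchs sequence). F7 is oxidised in the same flask with lithium tert-butyl peroxide (from t-BuOOH and LiN(SiMe3)2) to ynolate 3, which i-Pr3SiOTf traps as 4.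

Step 11. The aryl silyl ether may be partly lost in the warm amine and alcohol medium, a second hydroxymethylation may occur at C3, or the phenol ring may be aminomethylated. The fallback sets out from ketone 22 and comes back at racemic isoflavanone 25, passing through the isoflavone instead of the Mannich base. Heating 22 with Me2NCH(OMe)2 in toluene at 80 °C should give enaminone F8, which is not isolated and should close with loss of dimethylamine to the isoflavone 3-(2,2-dimethylchroman-6-yl)-8-(3-methylbut-2-enyl)-7-(triisopropylsilyloxy)-4H-chromen-4-one F9. Conjugate reduction of F9 with LiBH(s-Bu)3 in THF at −78 °C and protonation of the enolate should give 25.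

Further compounds

F1 | step 4 | 1,3-bis(methoxymethoxy)benzene (purchased) | COCOc1cccc(OCOC)c1
F2 | step 4 | 1,3-bis(methoxymethoxy)-2-(3-methylbut-2-enyl)benzene | COCOc1cccc(OCOC)c1CC=C(C)C
F3 | step 4 | 2,4-bis(methoxymethoxy)-3-(3-methylbut-2-enyl)benzaldehyde | COCOc1ccc(C=O)c(OCOC)c1CC=C(C)C
F4 | step 4 | 2,4-dihydroxy-3-(3-methylbut-2-enyl)benzaldehyde | CC(C)=CCc1c(O)ccc(C=O)c1O
F5 | step 1 | 4-methylpent-3-enal | CC(C)=CCC=O
F6 | step 1 | 1,1-dibromo-5-methylhexa-1,4-diene | CC(C)=CCC=C(Br)Br
F7 | step 1 | (5-methylhex-4-en-1-yn-1-yl)lithium | [Li]C#CCC=C(C)C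
F8 | step 11 | 3-(dimethylamino)-2-(2,2-dimethylchroman-6-yl)-1-[2-hydroxy-3-(3-methylbut-2-enyl)-4-(triisopropylsilyloxy)phenyl]prop-2-en-1-one | CN(C)C=C(C(=O)c1ccc(O[Si](C(C)C)(C(C)C)C(C)C)c(CC=C(C)C)c1O)c1ccc2c(c1)CCC(C)(C)O2
F9 | step 11 | 3-(2,2-dimethylchroman-6-yl)-8-(3-methylbut-2-enyl)-7-(triisopropylsilyloxy)-4H-chromen-4-one | CC(C)=CCc1c(O[Si](C(C)C)(C(C)C)C(C)C)ccc2c1OC=C(c1ccc3c(c1)CCC(C)(C)O3)C2=O
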